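## Retrosynthetic overview

1. Germacrane numbering is used: ten-membered carbocycle C1–C10 (C1=C10 and C4=C5 both ring-cis, E by CIP), γ-lactone ring O–C6–C7–C11–C12 with exocyclic C11=C13, C14 (CHO) on C10, C15 (CH2OAc) on C4.
2. End game: the C14 aldehyde comes from a silyl-protected CH2OH, and the 8R ester from the 8S alcohol by Mitsunobu inversion with 3-methylbutanoic acid.
3. Key disconnection C7–C8: the α-methylene-γ-butyrolactone holds the homoallylic alcohol retron C13=C11–C7–C8–O. The ten-membered ring (second ring) is therefore closed by polarity reversal of the butenolide β-carbon C7 (allylchromium from a 3-(bromomethyl)butenolide) onto a C8 aldehyde; C7, C8 and the exo-methylene arise together.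
4. The butenolide (first ring of the target) comes from ring-closing metathesis of a C6 2-(bromomethyl)acrylate. C1=C10 comes from a Wittig reaction with a formyl ylide. C4=C5 comes from a Horner–Wadsworth–Emmons reaction of a temporary α-phosphono lactone (C15, C4, C3, C2, C1), whose reduction tells C15–OH from C2–OH.
5. C2 and C6 come from (S)-glycidyl trityl ether and (S)-but-3-ene-1,2-diol; C7 and C8 are set in the key step.

Key step: step 21

## Route

Step 1
Reactants: 1 (2S)-but-3-ene-1,2-diol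
Product: 2 (4S)-4-ethenyl-2-(4-methoxyphenyl)-1,3-dioxolane (both acetal epimers)
Conditions: 4-MeOC6H4CH(OMe)2, CSA (cat.), CH2Cl2, rt
Reagents that add atoms: 4-methoxybenzaldehyde dimethyl acetal, COc1ccc(C(OC)OC)cc1
Why: Acid-catalysed transacetalization gives the five-membered p-methoxybenzylidene acetal of the 1,2-diol without touching the stereocenter.

Step 2
Reactants: 2 (4S)-4-ethenyl-2-(4-methoxyphenyl)-1,3-dioxolane
Product: 3 (2S)-2-[(4-methoxybenzyl)oxy]but-3-en-1-ol
Conditions: i-Bu2AlH (3 equiv), CH2Cl2, −78 → 0 °C; aqueous potassium sodium tartrate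
Reagents that add atoms: none
Why: Regioselective reductive acetal opening, in which aluminium binds the less hindered primary oxygen so that hydride delivery leaves the PMB group on the secondary allylic oxygen.

Step 3
Reactants: 3 (2S)-2-[(4-methoxybenzyl)oxy]but-3-en-1-ol
Product: 4 (2S)-2-[(4-methoxybenzyl)oxy]but-3-enal
Conditions: Dess–Martin periodinane, NaHCO3, CH2Cl2, 0 °C; used at once
Reagents that add atoms: none
Why: Dess–Martin oxidation under buffered non-basic conditions should give the α-alkoxy β,γ-unsaturated aldehyde without epimerization or migration of the alkene.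

Step 4
Reactants: 5 (S)-glycidyl trityl ether; 6 triethyl phosphonoacetate
Product: 8 diethyl [(5S)-2-oxo-5-(trityloxymethyl)oxolan-3-yl]phosphonate, via ring-opened hydroxy phosphonoester 7 (not isolated)
Conditions: NaOEt (1.1 equiv), EtOH, 70 °C; aqueous NH4Cl
Reagents that add atoms: none
Why: The stabilized phosphonoacetate carbanion opens the epoxide at its terminal carbon (SN2) and the alkoxide lactonizes with loss of ethoxide, so the C–O bond of the stereocenter (future C2) is never broken and the phosphonate-bearing carbon is an inconsequential mixture.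

Step 5
Reactants: 8 diethyl [(5S)-2-oxo-5-(trityloxymethyl)oxolan-3-yl]phosphonate; 4 (2S)-2-[(4-methoxybenzyl)oxy]but-3-enal
Product: 9 (3E,5S)-3-[(2S)-2-[(4-methoxybenzyl)oxy]but-3-en-1-ylidene]-5-(trityloxymethyl)oxolan-2-one
Conditions: NaH (1.0 equiv), THF, 0 °C; then 4, −78 → 0 °C
Reagents that add atoms: none
Why: Horner–Wadsworth–Emmons olefination of the α-phosphono lactone should favour the E-alkylidene lactone (branched C6 substituent trans to the lactone carbonyl, the C4=C5 geometry of the target), and the pre-formed weakly basic phosphonate anion at low temperature spares the stereocenter of 4.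

Step 6
Reactants: 9 (3E,5S)-3-[(2S)-2-[(4-methoxybenzyl)oxy]but-3-en-1-ylidene]-5-(trityloxymethyl)oxolan-2-one
Product: 10 (2S,4E,6S)-4-(hydroxymethyl)-6-[(4-methoxybenzyl)oxy]-1-(trityloxy)octa-4,7-dien-2-ol
Conditions: i-Bu2AlH (4 equiv), CH2Cl2, −78 → 0 °C; aqueous potassium sodium tartrate
Reagents that add atoms: none
Why: 1,2-Reduction of the α-alkylidene lactone through the lactol opens the temporary ring and releases C15–OH (primary, allylic) and C2–OH (secondary) as chemically distinct hydroxyls.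

Step 7
Reactants: 10 (2S,4E,6S)-4-(hydroxymethyl)-6-[(4-methoxybenzyl)oxy]-1-(trityloxy)octa-4,7-dien-2-ol
Product: 11 (2E,4S)-2-[(2S)-2-hydroxy-3-(trityloxy)propyl]-4-[(4-methoxybenzyl)oxy]hexa-2,5-dien-1-yl acetate
Conditions: AcCl (1.05 equiv), 2,4,6-collidine, CH2Cl2, −78 °C
Reagents that add atoms: acetyl chloride, CC(=O)Cl
Why: Kinetically selective acylation of the primary allylic alcohol over the hindered secondary alcohol at low temperature with a weak hindered base.

Step 8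
Reactants: 11 (2E,4S)-2-[(2S)-2-hydroxy-3-(trityloxy)propyl]-4-[(4-methoxybenzyl)oxy]hexa-2,5-dien-1-yl acetate
Product: 12 (2E,4S)-2-[(2S)-2-[(tert-butyldimethylsilyl)oxy]-3-(trityloxy)propyl]-4-[(4-methoxybenzyl)oxy]hexa-2,5-dien-1-yl acetate
Conditions: TBSOTf, 2,6-lutidine, CH2Cl2, −78 → 0 °C
Reagents that add atoms: tert-butyldimethylsilyl trifluoromethanesulfonate, CC(C)(C)[Si](C)(C)OS(=O)(=O)C(F)(F)F
Why: Silylation of the only free (secondary) hydroxyl with the reactive silyl triflate under buffered conditions.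

Step 9
Reactants: 12 (2E,4S)-2-[(2S)-2-[(tert-butyldimethylsilyl)oxy]-3-(trityloxy)propyl]-4-[(4-methoxybenzyl)oxy]hexa-2,5-dien-1-yl acetate
Product: 13 (2E,4S)-2-[(2S)-2-[(tert-butyldimethylsilyl)oxy]-3-hydroxypropyl]-4-[(4-methoxybenzyl)oxy]hexa-2,5-dien-1-yl acetate
Conditions: TsOH·H2O (0.1 equiv), MeOH/CH2Cl2 (1:1), 0 °C, short reaction time
Reagents that add atoms: none
Why: Mild acid methanolysis ionizes the trityl ether far faster than it touches the secondary TBS ether, the acetate or the bis-allylic PMB ether.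

Step 10
Reactants: 13 (2E,4S)-2-[(2S)-2-[(tert-butyldimethylsilyl)oxy]-3-hydroxypropyl]-4-[(4-methoxybenzyl)oxy]hexa-2,5-dien-1-yl acetate
Product: 14 (2E,4S)-2-[(2S)-2-[(tert-butyldimethylsilyl)oxy]-3-oxopropyl]-4-[(4-methoxybenzyl)oxy]hexa-2,5-dien-1-yl acetate
Conditions: Dess–Martin periodinane, NaHCO3, CH2Cl2, 0 °C → rt
Reagents that add atoms: none
Why: Dess–Martin oxidation gives the α-silyloxy aldehyde (C1) under neutral conditions that should not epimerize C2.

Step 11
Reactants: 15 (3-bromopropoxy)(tert-butyl)dimethylsilane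
Product: 16 {3-[(tert-butyldimethylsilyl)oxy]propyl}triphenylphosphonium bromide
Conditions: PPh3, MeCN, reflux
Reagents that add atoms: triphenylphosphine, c1ccc(cc1)P(c1ccccc1)c1ccccc1
Why: SN2 quaternization of triphenylphosphine by the primary bromide.

Step 12
Reactants: 16 {3-[(tert-butyldimethylsilyl)oxy]propyl}triphenylphosphonium bromide; 17 ethyl formate
Product: 19 4-[(tert-butyldimethylsilyl)oxy]-2-(triphenylphosphoranylidene)butanal, via non-stabilized ylide 18 (not isolated)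
Conditions: KOtBu (2.1 equiv), THF, 0 °C; then HCO2Et, 0 °C → rt
Reagents that add atoms: none
Why: The non-stabilized ylide is C-formylated by ethyl formate and the second equivalent of base deprotonates the acylphosphonium to the stable α-formyl ylide (ylide acylation).

Step 13
Reactants: 14 (2E,4S)-2-[(2S)-2-[(tert-butyldimethylsilyl)oxy]-3-oxopropyl]-4-[(4-methoxybenzyl)oxy]hexa-2,5-dien-1-yl acetate; 19 4-[(tert-butyldimethylsilyl)oxy]-2-(triphenylphosphoranylidene)butanal
Product: 20 (2E,4S)-2-[(2S,3E)-2,6-bis[(tert-butyldimethylsilyl)oxy]-4-formylhex-3-en-1-yl]-4-[(4-methoxybenzyl)oxy]hexa-2,5-dien-1-yl acetate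
Conditions: toluene, 90 °C
Reagents that add atoms: none
Why: The Wittig reaction of a formyl-stabilized ylide is thermodynamically controlled and should give the E-2-alkyl enal with C2 trans to the aldehyde carbon C14, which is the C1=C10 geometry of the target, under salt-free neutral conditions that spare the α-silyloxy stereocenter.

Step 14
Reactants: 20 (2E,4S)-2-[(2S,3E)-2,6-bis[(tert-butyldimethylsilyl)oxy]-4-formylhex-3-en-1-yl]-4-[(4-methoxybenzyl)oxy]hexa-2,5-dien-1-yl acetate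
Product: 21 (2E,4S)-2-[(2S,3E)-2,6-bis[(tert-butyldimethylsilyl)oxy]-4-(hydroxymethyl)hex-3-en-1-yl]-4-[(4-methoxybenzyl)oxy]hexa-2,5-dien-1-yl acetate
Conditions: NaBH4, CeCl3·7H2O, MeOH, −40 °C
Reagents that add atoms: none
Why: Luche 1,2-reduction takes the enal to the allylic alcohol and leaves the acetate untouched, so that C14 is no electrophile in the key step.

Step 15
Reactants: 21 (2E,4S)-2-[(2S,3E)-2,6-bis[(tert-butyldimethylsilyl)oxy]-4-(hydroxymethyl)hex-3-en-1-yl]-4-[(4-methoxybenzyl)oxy]hexa-2,5-dien-1-yl acetate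
Product: 22 (2E,4S)-2-[(2S,3E)-2,6-bis[(tert-butyldimethylsilyl)oxy]-4-{[(tert-butyldiphenylsilyl)oxy]methyl}hex-3-en-1-yl]-4-[(4-methoxybenzyl)oxy]hexa-2,5-dien-1-yl acetate
Conditions: TBDPSCl, imidazole, CH2Cl2, rt
Reagents that add atoms: tert-butyl(chloro)diphenylsilane, CC(C)(C)[Si](Cl)(c1ccccc1)c1ccccc1
Why: Silylation of the only free hydroxyl with the acid-robust TBDPS group, which later allows the primary TBS ether at C8 to be removed alone.

Step 16
Reactants: 22 (2E,4S)-2-[(2S,3E)-2,6-bis[(tert-butyldimethylsilyl)oxy]-4-{[(tert-butyldiphenylsilyl)oxy]methyl}hex-3-en-1-yl]-4-[(4-methoxybenzyl)oxy]hexa-2,5-dien-1-yl acetate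
Product: 23 (2E,4S)-2-[(2S,3E)-2,6-bis[(tert-butyldimethylsilyl)oxy]-4-{[(tert-butyldiphenylsilyl)oxy]methyl}hex-3-en-1-yl]-4-hydroxyhexa-2,5-dien-1-yl acetate
Conditions: DDQ (1.2 equiv), CH2Cl2/pH 7 buffer (10:1), 0 °C, short reaction time
Reagents that add atoms: none
Why: Oxidative PMB cleavage (benzylic hydride abstraction, then hydrolysis of the oxocarbenium ion) frees C6–OH, and the small excess of DDQ at 0 °C should keep the liberated bis-allylic alcohol from being oxidized further.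

Step 17
Reactants: 23 (2E,4S)-2-[(2S,3E)-2,6-bis[(tert-butyldimethylsilyl)oxy]-4-{[(tert-butyldiphenylsilyl)oxy]methyl}hex-3-en-1-yl]-4-hydroxyhexa-2,5-dien-1-yl acetate; 24 2-(bromomethyl)acrylic acid
Product: 25 (3S,4E)-6-acetoxy-5-{(2S,3E)-2,6-bis[(tert-butyldimethylsilyl)oxy]-4-{[(tert-butyldiphenylsilyl)oxy]methyl}hex-3-en-1-yl}hexa-1,4-dien-3-yl 2-(bromomethyl)prop-2-enoate
Conditions: DIC, DMAP (0.1 equiv), CH2Cl2, −20 → 0 °C
Reagents that add atoms: none
Why: Steglich esterification of the only free hydroxyl with retention at C6, the low temperature and catalytic DMAP limiting attack on the allylic bromide.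

Step 18
Reactants: 25 (3S,4E)-6-acetoxy-5-{(2S,3E)-2,6-bis[(tert-butyldimethylsilyl)oxy]-4-{[(tert-butyldiphenylsilyl)oxy]methyl}hex-3-en-1-yl}hexa-1,4-dien-3-yl 2-(bromomethyl)prop-2-enoate
Product: 26 (5R)-3-(bromomethyl)-5-[(1E,4S,5E)-2-(acetoxymethyl)-4,8-bis[(tert-butyldimethylsilyl)oxy]-6-{[(tert-butyldiphenylsilyl)oxy]methyl}octa-1,5-dien-1-yl]furan-2(5H)-one
Conditions: second-generation Grubbs catalyst (H2IMes)(PCy3)Cl2Ru=CHPh (10 mol %), toluene, 80 °C, 5 mM
Reagents that add atoms: none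
Why: Ring-closing metathesis, in which the ruthenium alkylidene loads on the monosubstituted C7 vinyl group and closes the five-membered butenolide onto the acrylate while the two trisubstituted alkenes stay spectators.

Step 19
Reactants: 26 (5R)-3-(bromomethyl)-5-[(1E,4S,5E)-2-(acetoxymethyl)-4,8-bis[(tert-butyldimethylsilyl)oxy]-6-{[(tert-butyldiphenylsilyl)oxy]methyl}octa-1,5-dien-1-yl]furan-2(5H)-one
Product: 27 (5R)-3-(bromomethyl)-5-[(1E,4S,5E)-2-(acetoxymethyl)-4-[(tert-butyldimethylsilyl)oxy]-6-{[(tert-butyldiphenylsilyl)oxy]methyl}-8-hydroxyocta-1,5-dien-1-yl]furan-2(5H)-one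
Conditions: 48% aqueous HF/MeCN (5:95), 0 °C
Reagents that add atoms: none
Why: Dilute HF cleaves the unhindered primary TBS ether much faster than the secondary TBS and the TBDPS ethers, and contains no nucleophilic amine that could attack the allylic bromide.

Step 20
Reactants: 27 (5R)-3-(bromomethyl)-5-[(1E,4S,5E)-2-(acetoxymethyl)-4-[(tert-butyldimethylsilyl)oxy]-6-{[(tert-butyldiphenylsilyl)oxy]methyl}-8-hydroxyocta-1,5-dien-1-yl]furan-2(5H)-one
Product: 28 (5R)-3-(bromomethyl)-5-[(1E,4S,5E)-2-(acetoxymethyl)-4-[(tert-butyldimethylsilyl)oxy]-6-{[(tert-butyldiphenylsilyl)oxy]methyl}-8-oxoocta-1,5-dien-1-yl]furan-2(5H)-one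
Conditions: Dess–Martin periodinane, NaHCO3, CH2Cl2, 0 °C; filtered and used at once
Reagents that add atoms: none
Why: Buffered Dess–Martin oxidation gives the β,γ-unsaturated C8 aldehyde without conjugation of the alkene and without touching the allylic bromide.

Step 21
Reactants: 28 (5R)-3-(bromomethyl)-5-[(1E,4S,5E)-2-(acetoxymethyl)-4-[(tert-butyldimethylsilyl)oxy]-6-{[(tert-butyldiphenylsilyl)oxy]methyl}-8-oxoocta-1,5-dien-1-yl]furan-2(5H)-one
Product: 30 (1(10)E,2S,4E,6R,7R,8S)-15-acetoxy-2-[(tert-butyldimethylsilyl)oxy]-14-[(tert-butyldiphenylsilyl)oxy]-8-hydroxygermacra-1(10),4,11(13)-trien-12,6-olide, via allylchromium dichloride 29 (not isolated)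
Conditions: CrCl2 (8 equiv), THF, 4 Å molecular sieves, rt; 28 added by syringe pump (final 2 mM); aqueous NH4Cl
Reagents that add atoms: none
Why: Two CrCl2 (divalent chromium) reduce the allylic C13–Br bond to the allylchromium (trivalent chromium) species 29, which adds through its γ-carbon C7 to the C8 aldehyde in a closed six-membered chair transition state, so that the C7–C8 bond forms while the alkene moves to C11=C13 (intramolecular Nozaki–Hiyama–Kishi allylation). The closest known reactions are chromium-mediated macrocyclizations of 2-(bromomethyl)enoates onto aldehydes that close ten-membered germacranolide rings and Barbier allylations of aldehydes with 3-(bromomethyl)furan-2(5H)-ones. The ten-membered carbocycle closes by a 10-exo-trig addition to the aldehyde (SE2′ at the allyl unit), helped by the two ring-cis trisubstituted alkenes that pre-fold the chain. C7 should be set by C6, the aldehyde adding to the butenolide face anti to the C5 substituent, which is also the trans ring fusion that the ten-membered ring takes up without an eclipsed C5–C6–C7–C8 torsion (7R). C8 should be set by the chair, in which the butenolide ring locks C6 trans to CH2Cr and the C9 chain lies pseudo-equatorial, so that the 7,8-anti alcohol (8S) is expected and is inverted in step 22. The step needs γ- over α-attack (the cyclic transition state), ring closure over oligomerization (slow addition to 2 mM) and one electrophile only (C14 is a silyl ether, the esters do not react with allylchromium reagents).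

Step 22
Reactants: 30 (1(10)E,2S,4E,6R,7R,8S)-15-acetoxy-2-[(tert-butyldimethylsilyl)oxy]-14-[(tert-butyldiphenylsilyl)oxy]-8-hydroxygermacra-1(10),4,11(13)-trien-12,6-olide; 31 3-methylbutanoic acid
Product: 32 (1(10)E,2S,4E,6R,7R,8R)-15-acetoxy-2-[(tert-butyldimethylsilyl)oxy]-14-[(tert-butyldiphenylsilyl)oxy]-8-[(3-methylbutanoyl)oxy]germacra-1(10),4,11(13)-trien-12,6-olide
Conditions: PPh3, DIAD (pre-mixed, 0 °C), toluene; then 31 and 30, 0 °C → rt
Reagents that add atoms: none
Why: Mitsunobu esterification, in which SN2 displacement of the C8 alkoxyphosphonium by the carboxylate inverts C8 from S to R and installs the 3-methylbutanoate in one operation, the pre-formed betaine keeping free phosphine away from the α-methylene lactone.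

Step 23
Reactants: 32 (1(10)E,2S,4E,6R,7R,8R)-15-acetoxy-2-[(tert-butyldimethylsilyl)oxy]-14-[(tert-butyldiphenylsilyl)oxy]-8-[(3-methylbutanoyl)oxy]germacra-1(10),4,11(13)-trien-12,6-olide
Product: 33 (1(10)E,2S,4E,6R,7R,8R)-15-acetoxy-2,14-dihydroxy-8-[(3-methylbutanoyl)oxy]germacra-1(10),4,11(13)-trien-12,6-olide
Conditions: HF·pyridine (excess), THF, 0 °C → rt
Reagents that add atoms: none
Why: Fluoride cleavage of both allylic silyl ethers under acidic non-basic conditions that should spare the three ester groups and the Michael acceptor.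

Step 24
Reactants: 33 (1(10)E,2S,4E,6R,7R,8R)-15-acetoxy-2,14-dihydroxy-8-[(3-methylbutanoyl)oxy]germacra-1(10),4,11(13)-trien-12,6-olide
Product: 34 (1(10)E,2S,4E,6R,7R,8R)-15-acetoxy-2-hydroxy-8-[(3-methylbutanoyl)oxy]-14-oxogermacra-1(10),4,11(13)-trien-12,6-olide (CNP0524123.1)
Conditions: TEMPO (0.2 equiv), PhI(OAc)2 (1.1 equiv), CH2Cl2, rt
Reagents that add atoms: none
Why: Oxoammonium oxidation (TEMPO/PhI(OAc)2) is selective for the primary allylic alcohol over the secondary one, and the E geometry keeps C2–OH from closing a lactol on the new C14 aldehyde.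

## Compound list

1 | (2S)-but-3-ene-1,2-diol | C=C[C@H](O)CO | starting material
2 | (4S)-4-ethenyl-2-(4-methoxyphenyl)-1,3-dioxolane (both acetal epimers) | C=C[C@H]1COC(c2ccc(OC)cc2)O1 | intermediate
3 | (2S)-2-[(4-methoxybenzyl)oxy]but-3-en-1-ol | C=C[C@H](OCc1ccc(OC)cc1)CO | intermediate
4 | (2S)-2-[(4-methoxybenzyl)oxy]but-3-enal | C=C[C@H](OCc1ccc(OC)cc1)C=O | intermediate
5 | (S)-glycidyl trityl ether, (2S)-2-[(triphenylmethoxy)methyl]oxirane | C1O[C@@H]1COC(c2ccccc2)(c2ccccc2)c2ccccc2 | starting material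
6 | triethyl phosphonoacetate | CCOC(=O)CP(=O)(OCC)OCC | starting material
7 | ethyl (4S)-2-(diethoxyphosphoryl)-4-hydroxy-5-(trityloxy)pentanoate (sodium alkoxide in the flask) | CCOC(=O)C(C[C@H](O)COC(c1ccccc1)(c1ccccc1)c1ccccc1)P(=O)(OCC)OCC | intermediate (not isolated)
8 | diethyl [(5S)-2-oxo-5-(trityloxymethyl)oxolan-3-yl]phosphonate (mixture at C3) | CCOP(=O)(OCC)C1C[C@H](OC1=O)COC(c2ccccc2)(c2ccccc2)c2ccccc2 | intermediate
9 | (3E,5S)-3-[(2S)-2-[(4-methoxybenzyl)oxy]but-3-en-1-ylidene]-5-(trityloxymethyl)oxolan-2-one | C=C[C@H](OCc1ccc(OC)cc1)/C=C1/C(=O)O[C@H](COC(c2ccccc2)(c2ccccc2)c2ccccc2)C1 | intermediate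
10 | (2S,4E,6S)-4-(hydroxymethyl)-6-[(4-methoxybenzyl)oxy]-1-(trityloxy)octa-4,7-dien-2-ol | C=C[C@H](OCc1ccc(OC)cc1)/C=C(/CO)C[C@H](O)COC(c1ccccc1)(c1ccccc1)c1ccccc1 | intermediate
11 | (2E,4S)-2-[(2S)-2-hydroxy-3-(trityloxy)propyl]-4-[(4-methoxybenzyl)oxy]hexa-2,5-dien-1-yl acetate | C=C[C@H](OCc1ccc(OC)cc1)/C=C(/COC(C)=O)C[C@H](O)COC(c1ccccc1)(c1ccccc1)c1ccccc1 | intermediate
12 | (2E,4S)-2-[(2S)-2-[(tert-butyldimethylsilyl)oxy]-3-(trityloxy)propyl]-4-[(4-methoxybenzyl)oxy]hexa-2,5-dien-1-yl acetate | C=C[C@H](OCc1ccc(OC)cc1)/C=C(/COC(C)=O)C[C@H](O[Si](C)(C)C(C)(C)C)COC(c1ccccc1)(c1ccccc1)c1ccccc1 | intermediate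
13 | (2E,4S)-2-[(2S)-2-[(tert-butyldimethylsilyl)oxy]-3-hydroxypropyl]-4-[(4-methoxybenzyl)oxy]hexa-2,5-dien-1-yl acetate | C=C[C@H](OCc1ccc(OC)cc1)/C=C(/COC(C)=O)C[C@H](O[Si](C)(C)C(C)(C)C)CO | intermediate
14 | (2E,4S)-2-[(2S)-2-[(tert-butyldimethylsilyl)oxy]-3-oxopropyl]-4-[(4-methoxybenzyl)oxy]hexa-2,5-dien-1-yl acetate | C=C[C@H](OCc1ccc(OC)cc1)/C=C(/COC(C)=O)C[C@H](O[Si](C)(C)C(C)(C)C)C=O | intermediate
15 | (3-bromopropoxy)(tert-butyl)dimethylsilane | BrCCCO[Si](C)(C)C(C)(C)C | starting material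
16 | {3-[(tert-butyldimethylsilyl)oxy]propyl}triphenylphosphonium bromide | [Br-].CC(C)(C)[Si](C)(C)OCCC[P+](c1ccccc1)(c1ccccc1)c1ccccc1 | intermediate
17 | ethyl formate | CCOC=O | starting material
18 | {3-[(tert-butyldimethylsilyl)oxy]propylidene}triphenylphosphorane | CC(C)(C)[Si](C)(C)OCCC=P(c1ccccc1)(c1ccccc1)c1ccccc1 | intermediate (not isolated)
19 | 4-[(tert-butyldimethylsilyl)oxy]-2-(triphenylphosphoranylidene)butanal | CC(C)(C)[Si](C)(C)OCCC(C=O)=P(c1ccccc1)(c1ccccc1)c1ccccc1 | intermediate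
20 | (2E,4S)-2-[(2S,3E)-2,6-bis[(tert-butyldimethylsilyl)oxy]-4-formylhex-3-en-1-yl]-4-[(4-methoxybenzyl)oxy]hexa-2,5-dien-1-yl acetate | C=C[C@H](OCc1ccc(OC)cc1)/C=C(/COC(C)=O)C[C@H](O[Si](C)(C)C(C)(C)C)/C=C(/C=O)CCO[Si](C)(C)C(C)(C)C | intermediate
21 | (2E,4S)-2-[(2S,3E)-2,6-bis[(tert-butyldimethylsilyl)oxy]-4-(hydroxymethyl)hex-3-en-1-yl]-4-[(4-methoxybenzyl)oxy]hexa-2,5-dien-1-yl acetate | C=C[C@H](OCc1ccc(OC)cc1)/C=C(/COC(C)=O)C[C@H](O[Si](C)(C)C(C)(C)C)/C=C(/CO)CCO[Si](C)(C)C(C)(C)C | intermediate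
22 | (2E,4S)-2-[(2S,3E)-2,6-bis[(tert-butyldimethylsilyl)oxy]-4-{[(tert-butyldiphenylsilyl)oxy]methyl}hex-3-en-1-yl]-4-[(4-methoxybenzyl)oxy]hexa-2,5-dien-1-yl acetate | C=C[C@H](OCc1ccc(OC)cc1)/C=C(/COC(C)=O)C[C@H](O[Si](C)(C)C(C)(C)C)/C=C(/CO[Si](c1ccccc1)(c1ccccc1)C(C)(C)C)CCO[Si](C)(C)C(C)(C)C | intermediate
23 | (2E,4S)-2-[(2S,3E)-2,6-bis[(tert-butyldimethylsilyl)oxy]-4-{[(tert-butyldiphenylsilyl)oxy]methyl}hex-3-en-1-yl]-4-hydroxyhexa-2,5-dien-1-yl acetate | C=C[C@H](O)/C=C(/COC(C)=O)C[C@H](O[Si](C)(C)C(C)(C)C)/C=C(/CO[Si](c1ccccc1)(c1ccccc1)C(C)(C)C)CCO[Si](C)(C)C(C)(C)C | intermediate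
24 | 2-(bromomethyl)acrylic acid | C=C(CBr)C(=O)O | starting material
25 | (3S,4E)-6-acetoxy-5-{(2S,3E)-2,6-bis[(tert-butyldimethylsilyl)oxy]-4-{[(tert-butyldiphenylsilyl)oxy]methyl}hex-3-en-1-yl}hexa-1,4-dien-3-yl 2-(bromomethyl)prop-2-enoate | C=C[C@H](OC(=O)C(=C)CBr)/C=C(/COC(C)=O)C[C@H](O[Si](C)(C)C(C)(C)C)/C=C(/CO[Si](c1ccccc1)(c1ccccc1)C(C)(C)C)CCO[Si](C)(C)C(C)(C)C | intermediate
26 | (5R)-3-(bromomethyl)-5-[(1E,4S,5E)-2-(acetoxymethyl)-4,8-bis[(tert-butyldimethylsilyl)oxy]-6-{[(tert-butyldiphenylsilyl)oxy]methyl}octa-1,5-dien-1-yl]furan-2(5H)-one | O=C1O[C@@H](C=C1CBr)/C=C(/COC(C)=O)C[C@H](O[Si](C)(C)C(C)(C)C)/C=C(/CO[Si](c1ccccc1)(c1ccccc1)C(C)(C)C)CCO[Si](C)(C)C(C)(C)C | intermediate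
27 | (5R)-3-(bromomethyl)-5-[(1E,4S,5E)-2-(acetoxymethyl)-4-[(tert-butyldimethylsilyl)oxy]-6-{[(tert-butyldiphenylsilyl)oxy]methyl}-8-hydroxyocta-1,5-dien-1-yl]furan-2(5H)-one | O=C1O[C@@H](C=C1CBr)/C=C(/COC(C)=O)C[C@H](O[Si](C)(C)C(C)(C)C)/C=C(/CO[Si](c1ccccc1)(c1ccccc1)C(C)(C)C)CCO | intermediate
28 | (5R)-3-(bromomethyl)-5-[(1E,4S,5E)-2-(acetoxymethyl)-4-[(tert-butyldimethylsilyl)oxy]-6-{[(tert-butyldiphenylsilyl)oxy]methyl}-8-oxoocta-1,5-dien-1-yl]furan-2(5H)-one | O=C1O[C@@H](C=C1CBr)/C=C(/COC(C)=O)C[C@H](O[Si](C)(C)C(C)(C)C)/C=C(/CO[Si](c1ccccc1)(c1ccccc1)C(C)(C)C)CC=O | intermediate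
29 | allylchromium dichloride (trivalent chromium) derived from 28, CH2CrCl2 in place of CH2Br | O=C1O[C@@H](C=C1C[Cr](Cl)Cl)/C=C(/COC(C)=O)C[C@H](O[Si](C)(C)C(C)(C)C)/C=C(/CO[Si](c1ccccc1)(c1ccccc1)C(C)(C)C)CC=O | intermediate (not isolated)
30 | (1(10)E,2S,4E,6R,7R,8S)-15-acetoxy-2-[(tert-butyldimethylsilyl)oxy]-14-[(tert-butyldiphenylsilyl)oxy]-8-hydroxygermacra-1(10),4,11(13)-trien-12,6-olide | C=C1C(=O)O[C@@H]2/C=C(/COC(C)=O)C[C@H](O[Si](C)(C)C(C)(C)C)/C=C(/CO[Si](c3ccccc3)(c3ccccc3)C(C)(C)C)C[C@H](O)[C@@H]12 | intermediate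
31 | 3-methylbutanoic acid (isovaleric acid) | CC(C)CC(=O)O | starting material
32 | (1(10)E,2S,4E,6R,7R,8R)-15-acetoxy-2-[(tert-butyldimethylsilyl)oxy]-14-[(tert-butyldiphenylsilyl)oxy]-8-[(3-methylbutanoyl)oxy]germacra-1(10),4,11(13)-trien-12,6-olide | C=C1C(=O)O[C@@H]2/C=C(/COC(C)=O)C[C@H](O[Si](C)(C)C(C)(C)C)/C=C(/CO[Si](c3ccccc3)(c3ccccc3)C(C)(C)C)C[C@@H](OC(=O)CC(C)C)[C@@H]12 | intermediate
33 | (1(10)E,2S,4E,6R,7R,8R)-15-acetoxy-2,14-dihydroxy-8-[(3-methylbutanoyl)oxy]germacra-1(10),4,11(13)-trien-12,6-olide | C=C1C(=O)O[C@@H]2/C=C(/COC(C)=O)C[C@H](O)/C=C(/CO)C[C@@H](OC(=O)CC(C)C)[C@@H]12 | intermediate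
34 | (1(10)E,2S,4E,6R,7R,8R)-15-acetoxy-2-hydroxy-8-[(3-methylbutanoyl)oxy]-14-oxogermacra-1(10),4,11(13)-trien-12,6-olide (CNP0524123.1) | C=C1C(=O)O[C@@H]2/C=C(/COC(C)=O)C[C@H](O)/C=C(/C=O)C[C@@H](OC(=O)CC(C)C)[C@@H]12 | target

## Step count and risks

Total step count: 24. Longest linear sequence: 21 steps (from 1 through steps 1–3, 5–10 and 13–24).

The three steps most likely to fail:

**Step 21 (key macrocyclization).** Intermolecular coupling or protonation of the allylchromium species may outrun ring closure. The aldehyde may add to the other butenolide face or through a chair with the chain axial, giving mixtures at C7 and C8. The chromium alkoxide at C8 may translactonize onto C12. The fallback sets out from 27 and changes the activation mode and the transition state. Stannylation of the allylic bromide with (Bu3Sn)2 and Pd2(dba)3 (cat.) in THF, the bromide reacting far faster than the allylic acetate, would give the allylstannane alcohol F1. Buffered Dess–Martin oxidation would give the stannyl aldehyde F2. BF3·OEt2 in CH2Cl2 at −78 °C under high dilution would then close the same C7–C8 bond by a Lewis-acid-promoted SE2′ addition through an open transition state, which favours the 7,8-syn relationship and should give the 8R alcohol F3. Acylation of F3 with 3-methylbutanoic anhydride and DMAP (retention) comes back to the route at 32, so that step 22 is not needed.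

**Step 22 (Mitsunobu inversion at C8).** Elimination from the hindered alkoxyphosphonium ion, esterification with retention through an acyloxyphosphonium pathway, or conjugate addition of the phosphine to the methylene lactone may take over. The fallback sets out from 30 and separates activation from displacement. Tf2O and pyridine at −30 °C would give the C8 triflate F4. Cesium 3-methylbutanoate (CsO2CCH2CHMe2) with 18-crown-6 in toluene would displace it with inversion and come back to the route at 32.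

**Step 5 (olefination that sets C4=C5).** The E/Z selectivity may erode, and the basic phosphonate anion may enolize aldehyde 4, with loss of the C6 configuration or migration of its alkene. The fallback sets out from 5 (and uses 4) and replaces the phosphonate by a salt-free stabilized phosphorane. Opening of 5 with dilithioacetate (acetic acid, two equivalents of LiN(i-Pr)2) and lactonization on mild acidification would give (5S)-5-(trityloxymethyl)oxolan-2-one F5. Enolization with LiN(SiMe3)2 and Me3SiCl followed by N-bromosuccinimide would give the α-bromo lactone F6. PPh3 in THF and then Et3N would give the phosphorane F7, whose Wittig reaction with 4 in CH2Cl2 at rt is reliably E-selective under neutral conditions and comes back to the route at 9.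

## Further compounds

F1 | step 21 | (5R)-5-[(1E,4S,5E)-2-(acetoxymethyl)-4-[(tert-butyldimethylsilyl)oxy]-6-{[(tert-butyldiphenylsilyl)oxy]methyl}-8-hydroxyocta-1,5-dien-1-yl]-3-[(tributylstannyl)methyl]furan-2(5H)-one | O=C1O[C@@H](C=C1C[Sn](CCCC)(CCCC)CCCC)/C=C(/COC(C)=O)C[C@H](O[Si](C)(C)C(C)(C)C)/C=C(/CO[Si](c1ccccc1)(c1ccccc1)C(C)(C)C)CCO
F2 | step 21 | (5R)-5-[(1E,4S,5E)-2-(acetoxymethyl)-4-[(tert-butyldimethylsilyl)oxy]-6-{[(tert-butyldiphenylsilyl)oxy]methyl}-8-oxoocta-1,5-dien-1-yl]-3-[(tributylstannyl)methyl]furan-2(5H)-one | O=C1O[C@@H](C=C1C[Sn](CCCC)(CCCC)CCCC)/C=C(/COC(C)=O)C[C@H](O[Si](C)(C)C(C)(C)C)/C=C(/CO[Si](c1ccccc1)(c1ccccc1)C(C)(C)C)CC=O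
F3 | step 21 | (1(10)E,2S,4E,6R,7R,8R)-15-acetoxy-2-[(tert-butyldimethylsilyl)oxy]-14-[(tert-butyldiphenylsilyl)oxy]-8-hydroxygermacra-1(10),4,11(13)-trien-12,6-olide | C=C1C(=O)O[C@@H]2/C=C(/COC(C)=O)C[C@H](O[Si](C)(C)C(C)(C)C)/C=C(/CO[Si](c3ccccc3)(c3ccccc3)C(C)(C)C)C[C@@H](O)[C@@H]12
F4 | step 22 | (1(10)E,2S,4E,6R,7S,8S)-15-acetoxy-2-[(tert-butyldimethylsilyl)oxy]-14-[(tert-butyldiphenylsilyl)oxy]-8-[(trifluoromethanesulfonyl)oxy]germacra-1(10),4,11(13)-trien-12,6-olide | C=C1C(=O)O[C@@H]2/C=C(/COC(C)=O)C[C@H](O[Si](C)(C)C(C)(C)C)/C=C(/CO[Si](c3ccccc3)(c3ccccc3)C(C)(C)C)C[C@H](OS(=O)(=O)C(F)(F)F)[C@@H]12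
F5 | step 5 | (5S)-5-(trityloxymethyl)oxolan-2-one | O=C1CC[C@H](O1)COC(c1ccccc1)(c1ccccc1)c1ccccc1
F6 | step 5 | (5S)-3-bromo-5-(trityloxymethyl)oxolan-2-one (mixture at C3) | O=C1C(Br)C[C@H](O1)COC(c1ccccc1)(c1ccccc1)c1ccccc1
F7 | step 5 | (5S)-3-(triphenylphosphoranylidene)-5-(trityloxymethyl)oxolan-2-one | O=C1C(=P(c2ccccc2)(c2ccccc2)c2ccccc2)C[C@H](O1)COC(c1ccccc1)(c1ccccc1)c1ccccc1
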